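**Plan**

- Retrosynthesis: the last step cuts no skeletal bond. The three benzene rings are traced back to three 4,5-dihydroxy-3-oxocyclohex-1-enecarbonyl (3-dehydroshikimoyl) rings. The three ester C(=O)–O bonds at O3, O4 and O5 of the core are cut next, giving tert-butyl shikimate and three molecules of a diol-protected 3-dehydroshikimic acid, all from shikimic acid.
- Forward: the acyl donor is made in three steps (diacetal on the trans C4/C5 diol, saponification, oxidation at C3). Three molecules of it are esterified onto one molecule of tert-butyl shikimate, and all protecting groups are removed with aqueous TFA. The three carbocyclic acyl rings are aromatised last; no permanent ring is closed anywhere.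
- Enabling feature: in each acyl ring C3′ is a ketone and C4′ carries a free hydroxyl, an α-ketol that can form the C3′–C4′ enediol. C5′–H and C6′–H2 then let the 3′,4′-diketone tautomerise to the 3,4,5-trihydroxyphenyl ring. The core ring has no ketone and stays a cyclohexene.
- Stereochemistry: C3 (R), C4 (S) and C5 (R) of the core come unchanged from natural (−)-shikimic acid, since every acylation is at oxygen and no C–O bond at these centres is broken. The stereocentres of the acyl rings are erased on aromatisation.

Key step: step 7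

Remark: primed locants (C3′ to C6′) denote the acyl rings, numbered as in shikimic acid; "diacetal" means the (2S,3S)-2,3-dimethoxybutane-2,3-diyl bridge between O4 and O5.

**Route**

Step 1
Reactants: 1 shikimic acid; 2 butane-2,3-dione
Product: 4 methyl shikimate 4,5-O-[(2S,3S)-2,3-dimethoxybutane-2,3-diyl] acetal, via methyl shikimate 3 (not isolated)
Conditions: CSA (cat.), MeOH, reflux; then 2, HC(OMe)3, reflux
Reagents that add atoms: methanol, CO; trimethyl orthoformate, COC(OC)OC (water scavenger whose methoxy groups exchange with methanol)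
Why: Fischer esterification followed by butane-2,3-diacetal formation, which selects the trans-diequatorial C4/C5 diol because only it gives a trans-fused chair dioxane with both methoxy groups axial (anomeric effect); this thermodynamic preference sets the two new acetal centres as (2S,3S) and leaves the allylic C3 hydroxyl free.

Step 2
Reactants: 4 methyl shikimate 4,5-O-[(2S,3S)-2,3-dimethoxybutane-2,3-diyl] acetal
Product: 5 shikimic acid 4,5-O-[(2S,3S)-2,3-dimethoxybutane-2,3-diyl] acetal (C3–OH free)
Conditions: LiOH·H2O, THF–H2O 3:1, 0 °C to rt; then 1 M HCl to pH 3 at 0 °C, EtOAc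
Reagents that add atoms: lithium hydroxide, [Li+].[OH-]
Why: Ester saponification is done before the ketone exists, so hydroxide never meets a β-alkoxy enone; the acetal is inert to base and should survive the brief cold acidification.

Step 3
Reactants: 5 shikimic acid 4,5-O-[(2S,3S)-2,3-dimethoxybutane-2,3-diyl] acetal
Product: 6 3-dehydroshikimic acid 4,5-O-[(2S,3S)-2,3-dimethoxybutane-2,3-diyl] acetal (4,5-protected 3-oxo acid)
Conditions: IBX (1.5 equiv), EtOAc, 70 °C; filtration
Reagents that add atoms: none
Why: IBX oxidation of a secondary allylic alcohol to the enone tolerates the free carboxylic acid, needs no base and leaves a spent oxidant that is filtered off, so the β-alkoxy enone is not exposed to eliminating conditions; the enolisable C4 centre should stay trans-fused because the diequatorial dioxane is the more stable ring fusion.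

Step 4
Reactants: 1 shikimic acid
Product: 7 tert-butyl shikimate (tert-butyl (3R,4S,5R)-3,4,5-trihydroxycyclohex-1-ene-1-carboxylate)
Conditions: Cl3CC(=NH)OtBu (2.5 equiv), THF (a little DMF for solubility), rt
Reagents that add atoms: tert-butyl 2,2,2-trichloroacetimidate, CC(C)(C)OC(=N)C(Cl)(Cl)Cl
Why: Acid-selective tert-butylation with a trichloroacetimidate, in which the carboxylic acid itself protonates the imidate and traps the tert-butyl cation while the three hydroxyls, which would need a strong Lewis acid, stay free.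

Step 5
Reactants: 7 tert-butyl shikimate; 6 3-dehydroshikimic acid 4,5-O-[(2S,3S)-2,3-dimethoxybutane-2,3-diyl] acetal (first of the three molecules taken up by each molecule of 7); 6 the same protected keto acid (second molecule); 6 the same protected keto acid (third molecule)
Product: 8 tert-butyl 3,4,5-tris-O-{4,5-O-[(2S,3S)-2,3-dimethoxybutane-2,3-diyl]-3-dehydroshikimoyl}shikimate
Conditions: 6 (3.6 equiv in all, 1.2 per hydroxyl), DIC (4 equiv), DMAP (0.5 equiv), CH2Cl2, 0 °C to rt
Reagents that add atoms: second molecule of acid 6 named above, OC(=O)C1=CC(=O)[C@H]2O[C@](C)(OC)[C@@](C)(OC)O[C@@H]2C1; third molecule of acid 6 named above, OC(=O)C1=CC(=O)[C@H]2O[C@](C)(OC)[C@@](C)(OC)O[C@@H]2C1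
Why: Threefold Steglich esterification, the standard way to acylate polyols exhaustively with hindered aroyl-type acids, in which each molecule of 7 takes up three molecules of 6 with loss of three molecules of water to the carbodiimide; the donor carboxyl sits on an sp2 carbon far from the acetal, so all three secondary hydroxyls should react, and the diequatorial C5′–O bond of the trans-fused acetal is poorly aligned with the enone π system, which disfavours E1cB loss of O5′ under the mild base.

Step 6
Reactants: 8 tert-butyl 3,4,5-tris-O-{4,5-O-[(2S,3S)-2,3-dimethoxybutane-2,3-diyl]-3-dehydroshikimoyl}shikimate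
Product: 9 tri-ketol precursor 3,4,5-tris-O-(3-dehydroshikimoyl)shikimic acid (each acyl group (4S,5R)-4,5-dihydroxy-3-oxocyclohex-1-ene-1-carbonyl)
Conditions: TFA–H2O 9:1, 0 °C to rt, short; evaporation, co-evaporation with toluene; used crude
Reagents that add atoms: none
Why: Aqueous TFA hydrolyses the three diacetals through oxocarbenium ions and cleaves the tert-butyl ester by loss of the tert-butyl cation in one operation; the three core esters and the allylic C3–O bond should hold because the alkene is deactivated by its conjugated carboxyl, and a cold, short exposure limits acid-promoted dehydration of the liberated ketols.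

Step 7
Reactants: 9 3,4,5-tris-O-(3-dehydroshikimoyl)shikimic acid
Product: 10 the target 3,4,5-tri-O-galloylshikimic acid ((3R,4S,5R)-3,4,5-tris(3,4,5-trihydroxybenzoyloxy)cyclohex-1-ene-1-carboxylic acid)
Conditions: Cu(OAc)2 (7 equiv), degassed AcOH–H2O 9:1, 40 °C, Ar; then 1 M HCl/EtOAc, Sephadex LH-20
Reagents that add atoms: none
Why: Proposed new method: each acyl ring is an α-ketol (C3′ ketone, C4′ hydroxyl) that binds divalent copper and enolises to the C3′–C4′ enediol; two one-electron transfers to Cu(OAc)2 give the 3′,4′-diketone, which enolises through C5′–H and then C6′–H to the 3,4,5-trihydroxybenzoyl ring, so three six-membered carbocycles become aromatic with no new skeletal bond. The closest known reaction types are the Cu(OAc)2–acetic acid oxidation of free 3-dehydroshikimic acid to gallic acid and the copper-mediated oxidation of acyloins to 1,2-diketones; new here is that the ketol sits in an O-acyl group and that three must react in one molecule. No ring is closed and no stereocentre is made: the six stereocentres of the acyl rings are erased, and C3, C4 and C5 of the core are untouched because the core ring has no ketone and cannot form an enediol. The selectivity needed is oxidation before loss of water from C5′, which would leave a 3,4-dihydroxybenzoyl group; a large excess of oxidant at high concentration (electron transfer is bimolecular, dehydration is not), the weakly acidic medium and the modest temperature should secure it. Exclusion of air keeps the new pyrogallol rings from copper-catalysed autoxidation, the monovalent copper acetate formed is removed in the acidic work-up, and acid rather than base leaves the three ester links in place.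

**Compound list**

1 | shikimic acid | O=C(O)C1=C[C@@H](O)[C@@H](O)[C@H](O)C1 | starting material
2 | butane-2,3-dione | CC(=O)C(C)=O | starting material
3 | methyl shikimate | COC(=O)C1=C[C@@H](O)[C@@H](O)[C@H](O)C1 | intermediate (not isolated)
4 | methyl shikimate 4,5-O-[(2S,3S)-2,3-dimethoxybutane-2,3-diyl] acetal | COC(=O)C1=C[C@@H](O)[C@H]2O[C@](C)(OC)[C@@](C)(OC)O[C@@H]2C1 | intermediate
5 | shikimic acid 4,5-O-[(2S,3S)-2,3-dimethoxybutane-2,3-diyl] acetal | OC(=O)C1=C[C@@H](O)[C@H]2O[C@](C)(OC)[C@@](C)(OC)O[C@@H]2C1 | intermediate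
6 | 3-dehydroshikimic acid 4,5-O-[(2S,3S)-2,3-dimethoxybutane-2,3-diyl] acetal | OC(=O)C1=CC(=O)[C@H]2O[C@](C)(OC)[C@@](C)(OC)O[C@@H]2C1 | intermediate
7 | tert-butyl shikimate | CC(C)(C)OC(=O)C1=C[C@@H](O)[C@@H](O)[C@H](O)C1 | intermediate
8 | tert-butyl 3,4,5-tris-O-{4,5-O-[(2S,3S)-2,3-dimethoxybutane-2,3-diyl]-3-dehydroshikimoyl}shikimate | CC(C)(C)OC(=O)C1=C[C@@H](OC(=O)C2=CC(=O)[C@H]3O[C@](C)(OC)[C@@](C)(OC)O[C@@H]3C2)[C@@H](OC(=O)C2=CC(=O)[C@H]3O[C@](C)(OC)[C@@](C)(OC)O[C@@H]3C2)[C@H](OC(=O)C2=CC(=O)[C@H]3O[C@](C)(OC)[C@@](C)(OC)O[C@@H]3C2)C1 | intermediate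
9 | 3,4,5-tris-O-(3-dehydroshikimoyl)shikimic acid | O=C(O)C1=C[C@@H](OC(=O)C2=CC(=O)[C@@H](O)[C@H](O)C2)[C@@H](OC(=O)C2=CC(=O)[C@@H](O)[C@H](O)C2)[C@H](OC(=O)C2=CC(=O)[C@@H](O)[C@H](O)C2)C1 | intermediate
10 | 3,4,5-tri-O-galloylshikimic acid | O=C(O)C1=C[C@@H](OC(=O)c2cc(O)c(O)c(O)c2)[C@@H](OC(=O)c2cc(O)c(O)c(O)c2)[C@H](OC(=O)c2cc(O)c(O)c(O)c2)C1 | target

**Count and risks**

Total step count: 7. Longest linear sequence: 6 steps (steps 1, 2, 3, 5, 6, 7); step 4 is the side branch to the core.

Steps most likely to fail:

Step 7. Oxidation of the three acyl rings may not keep pace with their dehydration, so that rings aromatised by water loss (one hydroxyl short) are built in beside the desired ones. Copper may also over-oxidise the pyrogallol rings once they form. The fallback uses known chemistry only, sets out from 7 and comes back at 10. Steglich esterification (DIC, DMAP, CH2Cl2) of 7 with three molecules of 3,4,5-tris(tert-butyldimethylsilyloxy)benzoic acid should give tert-butyl 3,4,5-tris-O-[3,4,5-tris(tert-butyldimethylsilyloxy)benzoyl]shikimate F1. Anhydrous TFA in CH2Cl2 at 0 °C should then cleave only the tert-butyl ester, giving 3,4,5-tris-O-[3,4,5-tris(tert-butyldimethylsilyloxy)benzoyl]shikimic acid F2. HF·pyridine in THF should finally remove the nine aryl silyl groups and deliver 10. Silyl ethers are preferred to benzyl ethers because hydrogenolysis would saturate the C1=C2 bond of the core.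

Step 5. The activated keto acid may lose the C5′ acetal oxygen by base-induced β-elimination and aromatise, or the third acylation may stall next to two bulky esters. The fallback sets out from 4 and comes back at 8; it carries the donor at the alcohol oxidation level, so that no enone is present during acylation. TBSCl and imidazole in DMF should convert 4 into methyl 3-O-(tert-butyldimethylsilyl)shikimate 4,5-O-[(2S,3S)-2,3-dimethoxybutane-2,3-diyl] acetal F3. LiOH in THF–H2O should give 3-O-(tert-butyldimethylsilyl)shikimic acid 4,5-O-[(2S,3S)-2,3-dimethoxybutane-2,3-diyl] acetal F4. Steglich coupling of three molecules of F4 with 7 should give tert-butyl 3,4,5-tris-O-{3-O-(tert-butyldimethylsilyl)-4,5-O-[(2S,3S)-2,3-dimethoxybutane-2,3-diyl]shikimoyl}shikimate F5. HF·pyridine should free the three allylic hydroxyls to give tert-butyl 3,4,5-tris-O-{4,5-O-[(2S,3S)-2,3-dimethoxybutane-2,3-diyl]shikimoyl}shikimate F6. Dess–Martin periodinane with NaHCO3 in CH2Cl2 should then oxidise the three C3′ alcohols to give 8.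

Step 6. The freshly liberated β-hydroxy ketone units may lose water under acid, or acetal hydrolysis next to the ketone may be slow enough to force longer exposure. The fallback sets out from 4 and comes back at 9; it unmasks the diols while C3′ is still an alcohol. The silyl ether F3, the acid F4 and the silylated triester F5 are made as in the fallback for step 5. TFA–H2O 9:1 applied to F5 should remove silyl, acetal and tert-butyl groups together from a substrate that has no ketone, giving 3,4,5-tris-O-shikimoylshikimic acid F7. Aerobic dehydrogenation over Pt/C in water at about 50 °C (Heyns oxidation) should then convert the three allylic, pseudoaxial C3′ hydroxyls into ketones and give 9. Catalytic platinum–oxygen oxidation of this type is the established way to oxidise the axial secondary hydroxyl of cyclitol acids such as quinic acid to the ketone while equatorial hydroxyls are left alone.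

**Further compounds**

F1 | step 7 | tert-butyl 3,4,5-tris-O-[3,4,5-tris(tert-butyldimethylsilyloxy)benzoyl]shikimate | CC(C)(C)OC(=O)C1=C[C@@H](OC(=O)c2cc(O[Si](C)(C)C(C)(C)C)c(O[Si](C)(C)C(C)(C)C)c(O[Si](C)(C)C(C)(C)C)c2)[C@@H](OC(=O)c2cc(O[Si](C)(C)C(C)(C)C)c(O[Si](C)(C)C(C)(C)C)c(O[Si](C)(C)C(C)(C)C)c2)[C@H](OC(=O)c2cc(O[Si](C)(C)C(C)(C)C)c(O[Si](C)(C)C(C)(C)C)c(O[Si](C)(C)C(C)(C)C)c2)C1
F2 | step 7 | 3,4,5-tris-O-[3,4,5-tris(tert-butyldimethylsilyloxy)benzoyl]shikimic acid | O=C(O)C1=C[C@@H](OC(=O)c2cc(O[Si](C)(C)C(C)(C)C)c(O[Si](C)(C)C(C)(C)C)c(O[Si](C)(C)C(C)(C)C)c2)[C@@H](OC(=O)c2cc(O[Si](C)(C)C(C)(C)C)c(O[Si](C)(C)C(C)(C)C)c(O[Si](C)(C)C(C)(C)C)c2)[C@H](OC(=O)c2cc(O[Si](C)(C)C(C)(C)C)c(O[Si](C)(C)C(C)(C)C)c(O[Si](C)(C)C(C)(C)C)c2)C1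
F3 | step 5 | methyl 3-O-(tert-butyldimethylsilyl)shikimate 4,5-O-[(2S,3S)-2,3-dimethoxybutane-2,3-diyl] acetal | COC(=O)C1=C[C@@H](O[Si](C)(C)C(C)(C)C)[C@H]2O[C@](C)(OC)[C@@](C)(OC)O[C@@H]2C1
F4 | step 5 | 3-O-(tert-butyldimethylsilyl)shikimic acid 4,5-O-[(2S,3S)-2,3-dimethoxybutane-2,3-diyl] acetal | OC(=O)C1=C[C@@H](O[Si](C)(C)C(C)(C)C)[C@H]2O[C@](C)(OC)[C@@](C)(OC)O[C@@H]2C1
F5 | step 5 | tert-butyl 3,4,5-tris-O-{3-O-(tert-butyldimethylsilyl)-4,5-O-[(2S,3S)-2,3-dimethoxybutane-2,3-diyl]shikimoyl}shikimate | CC(C)(C)OC(=O)C1=C[C@@H](OC(=O)C2=C[C@@H](O[Si](C)(C)C(C)(C)C)[C@H]3O[C@](C)(OC)[C@@](C)(OC)O[C@@H]3C2)[C@@H](OC(=O)C2=C[C@@H](O[Si](C)(C)C(C)(C)C)[C@H]3O[C@](C)(OC)[C@@](C)(OC)O[C@@H]3C2)[C@H](OC(=O)C2=C[C@@H](O[Si](C)(C)C(C)(C)C)[C@H]3O[C@](C)(OC)[C@@](C)(OC)O[C@@H]3C2)C1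
F6 | step 5 | tert-butyl 3,4,5-tris-O-{4,5-O-[(2S,3S)-2,3-dimethoxybutane-2,3-diyl]shikimoyl}shikimate | CC(C)(C)OC(=O)C1=C[C@@H](OC(=O)C2=C[C@@H](O)[C@H]3O[C@](C)(OC)[C@@](C)(OC)O[C@@H]3C2)[C@@H](OC(=O)C2=C[C@@H](O)[C@H]3O[C@](C)(OC)[C@@](C)(OC)O[C@@H]3C2)[C@H](OC(=O)C2=C[C@@H](O)[C@H]3O[C@](C)(OC)[C@@](C)(OC)O[C@@H]3C2)C1
F7 | step 6 | 3,4,5-tris-O-shikimoylshikimic acid | O=C(O)C1=C[C@@H](OC(=O)C2=C[C@@H](O)[C@@H](O)[C@H](O)C2)[C@@H](OC(=O)C2=C[C@@H](O)[C@@H](O)[C@H](O)C2)[C@H](OC(=O)C2=C[C@@H](O)[C@@H](O)[C@H](O)C2)C1
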